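(The earlier runs and the new flask are calculated for substances that don't exist.)

| flask | first end groups | scavenger | gas | remark | time |
|---|---|---|---|---|---|
| larch | 0.036 M | 0.039 M (fed, over 3.0 h) | 16 mM (held) | run made earlier; the fed solution adds 0.10 times the starting volume |  |
| birch | 0.057 M | 0.039 M (fed, over 3.0 h) | 16 mM (held) | run made earlier; the fed solution adds 0.10 times the starting volume |  |
| cedar | 0.026 M | 0.078 M (fed, over 3.0 h) | 16 mM (held) | run made earlier; the fed solution adds 0.10 times the starting volume |  |
| flask | 0.026 M | 0.0390 M (fed, over 3.0 h) | 16 mM (held) | the fed solution adds 0.10 times the starting volume | 15 h |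

- larch (time / h: first end groups / %, links / %): 0.500: 97.9, 1.8; 1.33: 93.5, 6.5; 2.50: 83.3, 17.6; 4.00: 70.6, 29.0; 5.00: 62.5, 39.7; 8.00: 38.4, 62.5; 10.0: 24.1, 74.5
- birch (time / h: first end groups / %, links / %): 0.667: 98.9, 0.3; 1.00: 96.5, 3.6; 1.50: 94.8, 7.1; 2.50: 86.4, 12.1; 4.00: 78.4, 21.5; 6.00: 66.2, 33.3; 10.0: 42.8, 56.8
- cedar (time / h: first end groups / %, links / %): 2.00: 84.0, 16.3; 4.00: 61.7, 38.2; 5.00: 55.0, 47.2; 8.00: 28.1, 74.3; 10.0: 13.5, 85.6

(scatter of a reading: 1 percentage point)

* part of the first end groups that has reacted at 15 h
* share of the unused second end groups that is free and not bound as idle adduct, at 15 h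

- amounts are per litre of the starting volume; all of the dose is in the solution fed
- at the start none of the gas is in solution
- the earlier runs do not show how much of second end groups is bound; that part of a forecast is a guess

1. At early times the larch run has barely moved, with 97.9 % of its first end groups still there at 0.500 h. After that, the percentages fall in a nearly straight line, so I read a consumption rate r in M/h. Larch has the flask's scavenger charge, and from 2.50 h to 8.00 h it gives r = 0.00294 M h⁻¹.

2. I fold the givens together. The lifetime of the flask's charge at this rate is τ = 8.85 h, and N = r × time / charge, the number of such lifetimes in the asked time, is 1.70. Because N is above one, I expect the flask's first end groups to be close to used up, with some tail.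

3. I test whether one number is enough. Cedar has the flask's charge of first end groups but twice the scavenger. Its r of 0.00229 M h⁻¹ gives N = 1.32, lower but still above one. For c the verdict stands. For fr, N is silent, since the readings do not show the bound part.

4. The forecast gives c = 97 % (90 % to 100 %) and fr = 30 % (5 % to 75 %): “The bound share is not determined by these data.”

The flask gives c = 98.5 % and fr = 95.9 %.

    scavenger + released group → scavenged by-product (k = 24.2 L mol⁻¹ min⁻¹)
    second end groups + released group ⇌ idle adduct, settled at all times (K = 2400 L mol⁻¹)
    gas ⇌ second end groups, rate k3*(csat - [second end groups]) (kL = 0.00385 min⁻¹)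
    first end groups + second end groups ⇌ links + released group (K = 1.90, k = 0.850 L mol⁻¹ min⁻¹)

At 15 h the flask keeps 1.5 % of its first end groups against 36 % of its scavenger, so first end groups are its limiting reagent. I carry N to a neighbour charged with 0.10 M of first end groups: taken at the larch rate, it comes to 0.441, below one, so I expect first end groups left over, but not how many. That neighbour keeps 52.1 % of its first end groups, and there scavenger is first to run out, with 0.0080 % of its charge left.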